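**Retrosynthetic overview**

1. Locants (quinone numbering): C1/C4 = C=O, C2 = C–OH, C3 = C–henicosyl, C5 = C–OMe, C6 = CH. Target ⇐ acetate cleavage and oxidative dealkylation at C1/C4 of aryl acetate 13, which already carries all four oxygens in differentiated form.
2. 13 ⇐ ring closure at C5–C6 by 6π-electrocyclization of an acyclic trienolate (C6=C1–C2=C3–C4=C5), then loss of MeOH from the C5 ketal. The triene is formed in the same flask by 4π opening of a cyclobutenolate (C2–C5 bond cleaved).
3. Cyclobutenolate ⇐ (1-ethoxyethenyl)lithium (C1, C6) + cyclobutenone monoketal 6 (C2–C5) ⇐ dimethyl squarate + henicosyl Grignard reagent.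
4. Enabling feature: ring atoms C2(O)–C3(alkyl)–C4(O)–C5(OMe) are a squaric acid unit with one oxygen traded for the chain. C5 can therefore enter as a dimethyl ketal, which keeps one methoxy on C5 and offers the other as the leaving group for aromatization. C6, the only ring CH, comes from a vinyl CH2.
5. Ring order: the purchased four-membered ring is temporary and is opened; the six-membered carbocycle, the only ring of the target, is closed in step 2.

Key step: step 2

Assumption: 1-bromohenicosane is taken as a catalogue compound (otherwise one Appel bromination from henicosan-1-ol).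

**Step 1**
Reactants: 1 (dimethyl squarate) and 2 (1-bromohenicosane)
Product: 6 2-henicosyl-3,4,4-trimethoxycyclobut-2-en-1-one, via henicosylmagnesium bromide 3 (not isolated), via bromomagnesium cyclobutenolate 4 (not isolated), via cyclobutenyl trifluoroacetate 5 (not isolated)
Conditions: 2, Mg, THF, 45 °C; add to 1, THF, −78 → −40 °C; (CF3CO)2O, −78 °C; then MeOH, −78 → 0 °C
Reagents that add atoms: methanol CO
Why: Grignard 1,2-addition to one squarate carbonyl, O-trifluoroacetylation and ionization should give a methoxy-stabilized cyclobutenyl cation that methanol captures at the distal methoxy-bearing carbon (the established one-flask entry to cyclobutenedione monoacetals), leaving the single carbonyl next to the chain-bearing carbon.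

**Step 2**
Reactants: 6 (2-henicosyl-3,4,4-trimethoxycyclobut-2-en-1-one) and 7 (ethyl vinyl ether)
Product: 13 6-ethoxy-2-henicosyl-3,4-dimethoxyphenyl acetate, via (1-ethoxyethenyl)lithium 8 (not isolated), via lithium cyclobutenolate 9 (not isolated), via lithium trienolate 10 (not isolated), via lithium cyclohexadienolate 11 (not isolated), via lithium phenolate 12 (not isolated)
Conditions: 7 (1.5 equiv), tBuLi, THF, −78 → 0 °C; then 6, −78 °C; warm to 23 °C, then 65 °C; then Ac2O, 0 → 23 °C
Reagents that add atoms: acetic anhydride CC(=O)OC(C)=O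
Why: Proposed new method: the vinyllithium should add 1,2 to the only carbonyl of 6, and alkoxide 9 should undergo strain- and oxyanion-driven conrotatory 4π opening of the C(O−)–C(OMe)2 bond to trienolate 10, whose thermal 6π-electrocyclization joins the ketene-acetal carbon C5 to the vinyl CH2 carbon C6; loss of methanol from the C5 ketal of 11 (next to C6H2) then aromatizes the ring irreversibly, leaves one methoxy on C5, and Ac2O caps the phenolate. The closest known reaction types are the Moore rearrangement (thermal ring expansion of 4-alkenyl-4-hydroxycyclobutenones to hydroquinones through dienylketenes) and the alkoxide-accelerated 4π-opening/electrocyclization cascades of squarate bis-adducts; new here is that a ketal (ketene O,O-acetal terminus) replaces the ketone (ketene terminus), so C5 ends as an aryl methyl ether and not as a phenol. Mode of closure of the six-membered ring: thermal disrotatory 6π-electrocyclization of a hexatriene whose central C2=C3 bond carries C1 and C4 on the same side, C5–C6 being the only σ-bond formed in the ring-closing event. No stereocentre survives, because C5 and C6 are sp3 only in 11 and the product is an achiral arene. The selectivity needed is outward rotation of the oxido group (inward rotation of the ethoxyvinyl group) in the ring opening, secured by the strong outward preference of O− donors and correctable by enolate isomerization at 65 °C; regiochemistry is fixed because 6 has one carbonyl and only the C5 ketal has a leaving group next to a C–H.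

**Step 3**
Reactants: 13 (6-ethoxy-2-henicosyl-3,4-dimethoxyphenyl acetate)
Product: 14 2-henicosyl-4-methoxy-3,6-dioxocyclohexa-1,4-dien-1-yl acetate
Conditions: (NH4)2Ce(NO3)6 (2.5 equiv), MeCN–THF–H2O, 0 °C
Reagents that add atoms: water O
Why: Oxidative dealkylation of a para-dialkoxyarene by tetravalent cerium (known quinone synthesis) should occur only across C1(OEt)/C4(OMe), the one para pair of ether oxygens, because the group para to C5–OMe is the non-oxidizable acetoxy group; water supplies the carbonyl oxygens and ethanol and methanol leave.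

**Step 4**
Reactants: 14 (2-henicosyl-4-methoxy-3,6-dioxocyclohexa-1,4-dien-1-yl acetate)
Product: 15 2-henicosyl-3-hydroxy-5-methoxycyclohexa-2,5-diene-1,4-dione (target)
Conditions: K2CO3 (1.2 equiv), MeOH–THF, 0 °C; then 1 M HCl
Reagents that add atoms: none
Why: Transesterification of the enol acetate (a vinylogous mixed anhydride) should be much faster than attack at ring carbon, methoxide exchange at C5 is degenerate, and acidification returns the free hydroxyquinone.

**Compound list**

1 | dimethyl squarate (3,4-dimethoxycyclobut-3-ene-1,2-dione) | COC1=C(OC)C(=O)C1=O | starting material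
2 | 1-bromohenicosane | CCCCCCCCCCCCCCCCCCCCCBr | starting material
3 | henicosylmagnesium bromide | CCCCCCCCCCCCCCCCCCCCC[Mg]Br | intermediate
4 | bromomagnesium 1-henicosyl-2,3-dimethoxy-4-oxocyclobut-2-en-1-olate (racemic) | CCCCCCCCCCCCCCCCCCCCCC1(O[Mg]Br)C(OC)=C(OC)C1=O | intermediate
5 | 1-henicosyl-2,3-dimethoxy-4-oxocyclobut-2-en-1-yl trifluoroacetate (racemic) | CCCCCCCCCCCCCCCCCCCCCC1(OC(=O)C(F)(F)F)C(OC)=C(OC)C1=O | intermediate
6 | 2-henicosyl-3,4,4-trimethoxycyclobut-2-en-1-one | CCCCCCCCCCCCCCCCCCCCCC1=C(OC)C(OC)(OC)C1=O | intermediate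
7 | ethyl vinyl ether (ethoxyethene) | CCOC=C | starting material
8 | (1-ethoxyethenyl)lithium | [Li]C(=C)OCC | intermediate
9 | lithium 1-(1-ethoxyethenyl)-2-henicosyl-3,4,4-trimethoxycyclobut-2-en-1-olate (racemic) | [Li+].[O-]C1(C(=C)OCC)C(CCCCCCCCCCCCCCCCCCCCC)=C(OC)C1(OC)OC | intermediate
10 | lithium (3E)-2-ethoxy-4-henicosyl-5,6,6-trimethoxyhexa-1,3,5-trien-3-olate | [Li+].C=C(OCC)/C([O-])=C(\C(OC)=C(OC)OC)CCCCCCCCCCCCCCCCCCCCC | intermediate
11 | lithium 2-ethoxy-6-henicosyl-4,4,5-trimethoxycyclohexa-1,5-dien-1-olate | [Li+].[O-]C1=C(OCC)CC(OC)(OC)C(OC)=C1CCCCCCCCCCCCCCCCCCCCC | intermediate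
12 | lithium 6-ethoxy-2-henicosyl-3,4-dimethoxyphenolate | [Li+].[O-]c1c(OCC)cc(OC)c(OC)c1CCCCCCCCCCCCCCCCCCCCC | intermediate
13 | 6-ethoxy-2-henicosyl-3,4-dimethoxyphenyl acetate | CC(=O)Oc1c(OCC)cc(OC)c(OC)c1CCCCCCCCCCCCCCCCCCCCC | intermediate
14 | 2-henicosyl-4-methoxy-3,6-dioxocyclohexa-1,4-dien-1-yl acetate | CC(=O)OC1=C(CCCCCCCCCCCCCCCCCCCCC)C(=O)C(OC)=CC1=O | intermediate
15 | 2-henicosyl-3-hydroxy-5-methoxycyclohexa-2,5-diene-1,4-dione | CCCCCCCCCCCCCCCCCCCCCC1=C(O)C(=O)C=C(OC)C1=O | target

**Step count and risks**

Total step count: 4. Longest linear sequence: 4 steps (1 → 6 → 13 → 14 → 15).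

Steps most likely to fail:

Step 2 (Proposed new method). After the four-membered ring has opened, electrocyclic closure of the crowded, all-donor trienolate may be slower than its protonation or oligomerization, so that material leaves the cascade as an open-chain ketene acetal and is hydrolysed at work-up. The fallback uses known chemistry and keeps the C5–C6 closure, now as the ketene-to-vinyl closure of a Moore rearrangement. It sets out from 1 and returns at 13.
- Addition of 8 to 1 at −78 °C with in-flask O-silylation (TBSOTf, 2,6-lutidine) should give 4-[(tert-butyldimethylsilyl)oxy]-4-(1-ethoxyethenyl)-2,3-dimethoxycyclobut-2-en-1-one F1.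
- 1,2-Addition of 3 to its remaining carbonyl should give 4-[(tert-butyldimethylsilyl)oxy]-4-(1-ethoxyethenyl)-1-henicosyl-2,3-dimethoxycyclobut-2-en-1-ol F2.
- (CF3CO)2O followed by buffered aqueous work-up should transpose F2, with loss of methanol, to 4-[(tert-butyldimethylsilyl)oxy]-4-(1-ethoxyethenyl)-3-henicosyl-2-methoxycyclobut-2-en-1-one F3, whose carbonyl carbon is C5.
- Heating F3 in toluene at 110 °C should trigger the Moore rearrangement and give 4-[(tert-butyldimethylsilyl)oxy]-5-ethoxy-3-henicosyl-2-methoxyphenol F4.
- O-Methylation (MeI, K2CO3, acetone) should give tert-butyl(6-ethoxy-2-henicosyl-3,4-dimethoxyphenoxy)dimethylsilane F5.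
- Desilylation (tetrabutylammonium fluoride, THF) should give 6-ethoxy-2-henicosyl-3,4-dimethoxyphenol F6, and acetylation (Ac2O, pyridine) returns to 13.

Step 1. The cyclobutenyl cation may be captured by trifluoroacetate or adventitious water instead of methanol, which ends in hydrolysis at work-up. Addition of the poorly soluble C21 Grignard reagent may also be slow at low temperature. The fallback sets out from 5 (made as in step 1, addition run at −40 °C if needed) and returns at 6. Deliberate aqueous quench should give the stable dione 3-henicosyl-4-methoxycyclobut-3-ene-1,2-dione F7. Its more electrophilic carbonyl (next to the methoxy-bearing carbon, not the vinylogous ester carbonyl) is then ketalized with MeOSiMe3 and catalytic Me3SiOTf in CH2Cl2 at −78 °C to give 6.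

Step 3. The acetate may be lost in the acidic aqueous oxidant before the arene is oxidized, which would allow dealkylation along the wrong O–O axis, and the electron-rich ring may be over-oxidized. The fallback sets out from 13 and returns at 14. Constant-current anodic oxidation of 13 in MeOH (LiClO4, 2,6-lutidine, carbon anode, undivided cell) should add methanol twice, at C1 and C4, to give the quinone bisketal 6-ethoxy-2-henicosyl-3,3,4,6-tetramethoxycyclohexa-1,4-dien-1-yl acetate F8. Brief treatment with dilute aqueous acetic acid in acetone should then hydrolyse both ketals to 14 without any metal oxidant.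

**Further compounds**

F1 | step 2 | 4-[(tert-butyldimethylsilyl)oxy]-4-(1-ethoxyethenyl)-2,3-dimethoxycyclobut-2-en-1-one (racemic) | CCOC(=C)C1(O[Si](C)(C)C(C)(C)C)C(OC)=C(OC)C1=O
F2 | step 2 | 4-[(tert-butyldimethylsilyl)oxy]-4-(1-ethoxyethenyl)-1-henicosyl-2,3-dimethoxycyclobut-2-en-1-ol (diastereomer mixture) | CCOC(=C)C1(O[Si](C)(C)C(C)(C)C)C(OC)=C(OC)C1(O)CCCCCCCCCCCCCCCCCCCCC
F3 | step 2 | 4-[(tert-butyldimethylsilyl)oxy]-4-(1-ethoxyethenyl)-3-henicosyl-2-methoxycyclobut-2-en-1-one (racemic) | CCOC(=C)C1(O[Si](C)(C)C(C)(C)C)C(CCCCCCCCCCCCCCCCCCCCC)=C(OC)C1=O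
F4 | step 2 | 4-[(tert-butyldimethylsilyl)oxy]-5-ethoxy-3-henicosyl-2-methoxyphenol | CCOc1cc(O)c(OC)c(CCCCCCCCCCCCCCCCCCCCC)c1O[Si](C)(C)C(C)(C)C
F5 | step 2 | tert-butyl(6-ethoxy-2-henicosyl-3,4-dimethoxyphenoxy)dimethylsilane | CCOc1cc(OC)c(OC)c(CCCCCCCCCCCCCCCCCCCCC)c1O[Si](C)(C)C(C)(C)C
F6 | step 2 | 6-ethoxy-2-henicosyl-3,4-dimethoxyphenol | CCOc1cc(OC)c(OC)c(CCCCCCCCCCCCCCCCCCCCC)c1O
F7 | step 1 | 3-henicosyl-4-methoxycyclobut-3-ene-1,2-dione | COC1=C(CCCCCCCCCCCCCCCCCCCCC)C(=O)C1=O
F8 | step 3 | 6-ethoxy-2-henicosyl-3,3,4,6-tetramethoxycyclohexa-1,4-dien-1-yl acetate (racemic) | CCOC1(OC)C=C(OC)C(OC)(OC)C(CCCCCCCCCCCCCCCCCCCCC)=C1OC(C)=O
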